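**Retrosynthetic overview**
- C10–Br is installed last: ring enone → 10,11-epoxide → HBr opening at C10 and dehydration.
- C7=C8 comes from dehydration of an aldol; the C7–C8 bond itself is made in an electrochemical (sacrificial zinc anode) Reformatsky-type coupling of an α'-mesyloxy cyclopentenone with methyl (E)-7-oxohept-5-enoate.
- C12–C13 and the C12 carbinol come from 1,2-addition of (Z)-oct-2-enylbarium to a sugar-derived cyclopentenone acetonide, anti to the acetonide.
- Rings: the only ring (the cyclopentene) is bought in the sugar-derived enone; no ring is formed. Its two sugar stereocentres control C12 and are then destroyed (C9 → C=O; the C8 oxygen is expelled in the electrochemical step).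

Assumption: enone 3, the (3aS,6aS) antipode of the usual D-ribose cyclopentenone acetonide, is taken as a purchasable carbohydrate-derived building block (D-mannose series, or D-ribose by the inverted sequence). Prostanoid numbering (C1 = ester carbon) is used for locants.

**Step 1**
Reactants: 1, (Z)-oct-2-en-1-ol
Product: 2, (Z)-1-chlorooct-2-ene
Conditions: MsCl, s-collidine, LiCl, DMF, 0 °C
Reagents that add atoms: lithium chloride, [Li+].[Cl-]
Why: Collington–Meyers chlorination (in situ mesylate, SN2 by chloride) converts the primary allylic alcohol to the chloride without allylic transposition or Z→E isomerisation.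

**Step 2**
Reactants: 2, (Z)-1-chlorooct-2-ene; 3, (3aS,6aS)-2,2-dimethyl-3a,6a-dihydro-4H-cyclopenta[d][1,3]dioxol-4-one
Product: 4, (3aS,4R,6aS)-2,2-dimethyl-4-[(2Z)-oct-2-en-1-yl]-3a,6a-dihydro-4H-cyclopenta[d][1,3]dioxol-4-ol
Conditions: Rieke Ba (BaI2, lithium biphenylide, THF, rt); 2, −78 °C; then 3, −78 °C; NH4Cl quench at −78 °C
Reagents that add atoms: none
Why: Allylbarium 1,2-addition: allylic barium reagents attack carbonyls through the α-carbon with retention of Z geometry and add 1,2 to enones, and attack on the convex face anti to the cis-fused acetonide sets C12 as R (new OH cis to the acetonide oxygens) under control of the two sugar stereocentres.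

**Step 3**
Reactants: 4
Product: 5, (1R,4S,5S)-1-[(2Z)-oct-2-en-1-yl]cyclopent-2-ene-1,4,5-triol (all three OH cis)
Conditions: AcOH–H2O 4:1, 40 °C
Reagents that add atoms: none
Why: Mild acid hydrolysis of the isopropylidene acetal, which touches no stereocentre and is gentle enough for the tertiary allylic alcohol.

**Step 4**
Reactants: 5
Product: 6, (4R,5R)-4,5-dihydroxy-4-[(2Z)-oct-2-en-1-yl]cyclopent-2-en-1-one
Conditions: activated MnO2, acetone, rt
Reagents that add atoms: none
Why: MnO2 oxidises only the allylic secondary alcohol (C9) to the enone and leaves the C8 secondary alcohol, the tertiary C12 alcohol and the isolated Z-alkene untouched.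

**Step 5**
Reactants: 6
Product: 7, (1R,2R)-2-hydroxy-2-[(2Z)-oct-2-en-1-yl]-5-oxocyclopent-3-en-1-yl methanesulfonate
Conditions: Ms2O, pyridine, CH2Cl2, −20 °C; used crude
Reagents that add atoms: methanesulfonic anhydride, CS(=O)(=O)OS(C)(=O)=O
Why: Selective O-sulfonylation of the secondary α-ketol hydroxyl (the tertiary OH is too hindered, and its cis relationship to the mesylate prevents epoxide closure) puts a reducible leaving group at C8 only.

**Step 6**
Reactants: 8, methyl hex-5-enoate; 9, (E)-crotonaldehyde
Product: 10, methyl (5E)-7-oxohept-5-enoate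
Conditions: Hoveyda–Grubbs II (2 mol %), CH2Cl2, 40 °C
Reagents that add atoms: none
Why: Olefin cross-metathesis of a terminal alkene with crotonaldehyde gives the E-enal selectively, with propene as the only by-product.

**Step 7**
Reactants: 7; 10 (1.5 equiv)
Product: 11, methyl (5E)-7-hydroxy-7-{(2R)-2-hydroxy-2-[(2Z)-oct-2-en-1-yl]-5-oxocyclopent-3-en-1-yl}hept-5-enoate (mixture of C7/C8 diastereomers)
Conditions: undivided cell, Zn anode, graphite cathode, n-Bu4NBF4 (0.1 M), DMF–THF 1:1, constant current 4 mA cm⁻², 2.2 F mol⁻¹, −10 °C, 10 present throughout; aq. NH4Cl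
Reagents that add atoms: none
Why: Proposed new method: a sacrificial-zinc-anode electro-Reformatsky aldol on an α'-sulfonyloxy enone bearing a free γ-hydroxyl. The Zn²⁺/Zn couple holds the cathode near −1.1 V vs SCE, where the α-mesyloxy ketone undergoes two-electron C8–O cleavage (directly or via electrodeposited Zn) to a regiodefined cross-conjugated zinc enolate, while the enal (about −1.8 V), the ring enone and the ester are not reduced. The vinylogous γ-oxygen at C12 is a free OH and therefore not a leaving group, so C12 is untouched, and the enolate adds to aldehyde 10 to form C7–C8; the new C7/C8 stereocentres are removed in Step 8. Closest known chemistry: the sacrificial-anode electrochemical Reformatsky reaction of α-halo carbonyls, and Zn- or SmI2-mediated reductive aldols of α-heterosubstituted ketones.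

**Step 8**
Reactants: 11
Product: 12, methyl (5E,7Z,12R,14Z)-12-hydroxy-9-oxoprosta-5,7,10,14-tetraen-1-oate
Conditions: MsCl, Et3N, CH2Cl2, −20 → 0 °C; then DBU, 0 °C; chromatography
Reagents that add atoms: none
Why: Mesylation of the secondary allylic C7–OH (tertiary OH inert) and E1cB elimination give the cross-conjugated dienone as both C7 isomers; the 7Z isomer 12 is separated and the 7E isomer is recycled by photo-equilibration (350 nm).

**Step 9**
Reactants: 12
Product: 13, methyl (5E,7Z,14Z)-10,11-epoxy-12-hydroxy-9-oxoprosta-5,7,14-trien-1-oate (C12 unchanged; epoxide configuration immaterial)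
Conditions: t-BuOOH (decane), DBU, CH2Cl2, 0 °C
Reagents that add atoms: tert-butyl hydroperoxide, CC(C)(C)OO
Why: Weitz–Scheffer nucleophilic epoxidation, in which the peroxide anion adds at the ring β-carbon C11 (the simple enone terminus, H-bond-directed by the C12–OH, where soft nucleophiles attack dienones of this type) and does not touch the electron-rich Z-alkene; both new stereocentres are destroyed in Step 10.

**Step 10**
Reactants: 13
Product: 14, methyl (5E,7Z,12R,14Z)-10-bromo-12-hydroxy-9-oxoprosta-5,7,10,14-tetraen-1-oate (bromoclavulone III)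
Conditions: 48 % aq. HBr (1.5 equiv), THF, 0 → 25 °C; chromatography (removes any 7E isomer)
Reagents that add atoms: hydrogen bromide, Br
Why: Classical α,β-epoxy ketone → α-halo enone conversion: bromide opens the protonated epoxide at C10 (α to C=O, away from neopentyl C11) and the resulting β-hydroxy ketone dehydrates to the 2-bromo enone, while the tertiary alcohol γ to the enone does not ionise and the Z-alkene does not add aqueous HBr at this temperature.

**Compound list**
1 | (Z)-oct-2-en-1-ol | CCCCC/C=C\CO | starting material
2 | (Z)-1-chlorooct-2-ene | CCCCC/C=C\CCl | intermediate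
3 | (3aS,6aS)-2,2-dimethyl-3a,6a-dihydro-4H-cyclopenta[d][1,3]dioxol-4-one | O=C1C=C[C@@H]2OC(C)(C)O[C@H]12 | starting material
4 | (3aS,4R,6aS)-2,2-dimethyl-4-[(2Z)-oct-2-en-1-yl]-3a,6a-dihydro-4H-cyclopenta[d][1,3]dioxol-4-ol | CCCCC/C=C\C[C@@]1(O)C=C[C@@H]2OC(C)(C)O[C@H]12 | intermediate
5 | (1R,4S,5S)-1-[(2Z)-oct-2-en-1-yl]cyclopent-2-ene-1,4,5-triol | CCCCC/C=C\C[C@@]1(O)C=C[C@H](O)[C@@H]1O | intermediate
6 | (4R,5R)-4,5-dihydroxy-4-[(2Z)-oct-2-en-1-yl]cyclopent-2-en-1-one | CCCCC/C=C\C[C@@]1(O)C=CC(=O)[C@@H]1O | intermediate
7 | (1R,2R)-2-hydroxy-2-[(2Z)-oct-2-en-1-yl]-5-oxocyclopent-3-en-1-yl methanesulfonate | CCCCC/C=C\C[C@@]1(O)C=CC(=O)[C@@H]1OS(C)(=O)=O | intermediate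
8 | methyl hex-5-enoate | C=CCCCC(=O)OC | starting material
9 | (E)-crotonaldehyde | C/C=C/C=O | starting material
10 | methyl (5E)-7-oxohept-5-enoate | O=C/C=C/CCCC(=O)OC | intermediate
11 | methyl (5E)-7-hydroxy-7-{(2R)-2-hydroxy-2-[(2Z)-oct-2-en-1-yl]-5-oxocyclopent-3-en-1-yl}hept-5-enoate (C7/C8 diastereomers) | CCCCC/C=C\C[C@@]1(O)C=CC(=O)C1C(O)/C=C/CCCC(=O)OC | intermediate
12 | methyl (5E,7Z,12R,14Z)-12-hydroxy-9-oxoprosta-5,7,10,14-tetraen-1-oate | CCCCC/C=C\C[C@@]1(O)C=CC(=O)/C1=C\C=C\CCCC(=O)OC | intermediate
13 | methyl (5E,7Z,14Z)-10,11-epoxy-12-hydroxy-9-oxoprosta-5,7,14-trien-1-oate | CCCCC/C=C\C[C@@]1(O)C2OC2C(=O)/C1=C\C=C\CCCC(=O)OC | intermediate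
14 | bromoclavulone III, methyl (5E,7Z,12R,14Z)-10-bromo-12-hydroxy-9-oxoprosta-5,7,10,14-tetraen-1-oate | CCCCC/C=C\C[C@@]1(O)C=C(Br)C(=O)/C1=C\C=C\CCCC(=O)OC | target

**Step count**
Total: 10 steps. Longest linear sequence: 9 steps (1 → 2 → 4 → 5 → 6 → 7 → 11 → 12 → 13 → 14).

**Three steps most likely to fail, with fallbacks**
1. Step 7 (proposed new electro-Reformatsky aldol). Risks are protonation of the zinc enolate by the free OH, giving the deoxy ketone, or competing enone reduction. Fallback with known chemistry: remove the C8 mesylate reductively (Zn/AcOH or SmI2/MeOH, a standard α-sulfonyloxy ketone reduction) to give 4-hydroxy-4-[(Z)-oct-2-enyl]cyclopent-2-enone, protect it as the TES ether, form the kinetic α'-lithium enolate (LDA, −78 °C), add 10, and dehydrate with MsCl/Et3N. This is the base-mediated aldol used for clavulone-type dienones.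
2. Step 9 (epoxidation of the dienone). Risks are attack at the exocyclic dienone terminus and base-induced 7Z/7E scrambling. Fallback: halogenate before the α-chain is attached. On the TES-protected deoxy hydroxy-enone from the fallback above (only one enone present), carry out H2O2/NaOH epoxidation and HBr opening, then the LDA aldol with 10 and dehydration on the 2-bromo enone.
3. Step 2 (Rieke barium allylation). Risks are α/γ selectivity, Z retention and enolisation of 3. Fallback: allylmagnesium bromide 1,2-addition to 3 (same acetonide facial control), then Z-selective Ru-catalysed cross-metathesis with 1-heptene; alternatively propargylmagnesium bromide addition, alkylation of the terminal alkyne with 1-iodopentane and Lindlar reduction.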